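**Plan**
- Retrosynthesis: the C1 carbinol goes back to a ketone, the C10=C20 and C6=C7 double bonds to a saturated 7-hydroxy lactone, ring B is cut at C6–C7 (pinacol coupling of two aldehydes), and ring A is cut at C3–C4 and C5–C10 (Diels–Alder).
- Enabling feature: the γ-lactone C19–O–C6 is cis-fused to ring A across C4–C5, with the methyl-bearing quaternary C4 next to C5. This is a 3-methylbutenolide whose C4=C5 bond can take up C3, C2, C1 and C10 as a 2-silyloxydiene.
- Forward: ring C is carried from the start as a 1,2,4-trimethoxyarene (isopropyl at C13, masked formyl C7 on C8, chain C20–C10–C1–C2–C3 on C9). Ring A and the lactone arise together in the cycloaddition, ring B by SmI2 pinacol closure, then C6=C7, C10=C20, the quinone, and last the C1 carbinol.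
- Stereochemistry: the C6 acetal centre, fixed by crystallising the (−)-menthol acetal, sends the diene to the opposite face and so sets C4 (S) and C5 (R). C1 (R) comes from hydride attack on the convex face of the tricyclic enone. The C10, C6 and C7 centres are transient.

Key step: step 12

Remarks: atoms are numbered as in the icetexane [9(10→20)abeo-abietane] skeleton, in which the target is 1R,4S,5R. Ar = 2-(5,5-dimethyl-1,3-dioxan-2-yl)-4-isopropyl-3,5,6-trimethoxyphenyl; Ar' = 2-formyl-4-isopropyl-3,5,6-trimethoxyphenyl; Men = (1R,2S,5R)-menthyl.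
Assumption: the 5R epimer of acetal 4 is the one that crystallises. Centres that are destroyed later are drawn as the expected isomer (C1 in 17–23, C10 in 15–24) or left open where a mixture is expected (C6 in 18, C6/C7 in 20 and 21).

**Route**

Step 1
Reactants: 1 citraconic anhydride
Product: 2 5-hydroxy-3-methylfuran-2(5H)-one (racemic lactol)
Conditions: LiAlH(OtBu)3 (1.05 equiv), THF, −40 to −15 °C; then 2 M HCl
Reagents that add atoms: none
Why: Partial hydride reduction of a cyclic anhydride, in which the bulky alkoxyaluminium hydride should attack the less hindered carbonyl remote from the methyl group and the aluminate of the lactol resists further reduction at low temperature, so that the methyl group ends up α to the remaining lactone carbonyl.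

Step 2
Reactants: 2 5-hydroxy-3-methylfuran-2(5H)-one; 3 (−)-menthol
Product: 4 (5R)-5-(MenO)-3-methylfuran-2(5H)-one
Conditions: camphorsulfonic acid (cat.), toluene, reflux, Dean–Stark; crystallisation from hexane; mother liquor re-equilibrated with acid
Reagents that add atoms: none
Why: Acid-catalysed acetalisation of the lactol gives both C5 epimers, which interconvert through the oxocarbenium ion, and the 5R epimer is expected to crystallise, so the acetal centre (future C6) is set by crystallisation of one menthol-derived diastereomer.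

Step 3
Reactants: 5 1,2,4-trimethoxybenzene
Product: 6 2-(2,3,6-trimethoxyphenyl)propan-2-ol
Conditions: n-BuLi, THF, 0 °C; acetone, −78 °C to rt; then H2O
Reagents that add atoms: acetone, CC(C)=O
Why: Directed ortho-lithiation takes place at C3, the position flanked by two methoxy groups, and the aryllithium undergoes 1,2-addition to acetone.

Step 4
Reactants: 6 2-(2,3,6-trimethoxyphenyl)propan-2-ol
Product: 7 2-isopropyl-1,3,4-trimethoxybenzene
Conditions: Et3SiH, CF3CO2H, CH2Cl2, 0 °C
Reagents that add atoms: none
Why: Ionic hydrogenation, in which the tertiary benzylic cation formed in acid is reduced by the silane to the isopropyl group.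

Step 5
Reactants: 7 2-isopropyl-1,3,4-trimethoxybenzene
Product: 8 3-isopropyl-2,4,5-trimethoxybenzaldehyde
Conditions: Cl2CHOMe, TiCl4, CH2Cl2, −78 to 0 °C; then H2O
Reagents that add atoms: dichloromethyl methyl ether, COC(Cl)Cl; water, O
Why: Rieche formylation, an electrophilic aromatic substitution that should go to the free position that is ortho to one methoxy group and para to another, which places the future C7 on C8.

Step 6
Reactants: 8 3-isopropyl-2,4,5-trimethoxybenzaldehyde
Product: 9 2-(3-isopropyl-2,4,5-trimethoxyphenyl)-5,5-dimethyl-1,3-dioxane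
Conditions: 2,2-dimethylpropane-1,3-diol, pyridinium p-toluenesulfonate (cat.), toluene, reflux, Dean–Stark
Reagents that add atoms: 2,2-dimethylpropane-1,3-diol, OCC(C)(C)CO
Why: Acetalisation masks the formyl group against the organometallic steps that follow, and C7 is kept at the aldehyde level because benzylic C–O derivatives of this electron-rich ring would ionise in the later acid hydrolysis whereas the aldehyde is inert.

Step 7
Reactants: 9 2-(3-isopropyl-2,4,5-trimethoxyphenyl)-5,5-dimethyl-1,3-dioxane
Product: 10 2-(2-iodo-5-isopropyl-3,4,6-trimethoxyphenyl)-5,5-dimethyl-1,3-dioxane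
Conditions: n-BuLi, TMEDA, Et2O, 0 °C; I2, −78 °C
Reagents that add atoms: iodine, [I][I]
Why: Directed ortho-metalation at the single remaining ring hydrogen, which lies between a methoxy group and the acetal, followed by iodination of the aryllithium.

Step 8
Reactants: 10 2-(2-iodo-5-isopropyl-3,4,6-trimethoxyphenyl)-5,5-dimethyl-1,3-dioxane
Product: 11 3-Ar-propanal
Conditions: Pd(OAc)2 (5 mol %), Bu4NCl, NaHCO3, allyl alcohol, DMF, 50 °C
Reagents that add atoms: allyl alcohol, C=CCO
Why: Heck reaction with an allylic alcohol under ligand-free phase-transfer conditions, in which β-hydride elimination after carbopalladation runs toward the carbinol carbon and the enol tautomerises to the 3-arylpropanal (C20–C10–C1).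

Step 9
Reactants: 11 3-Ar-propanal
Product: 12 5-Ar-pent-1-en-3-ol (racemic)
Conditions: CH2=CHMgBr, THF, −78 °C; then H2O
Reagents that add atoms: vinylmagnesium bromide, C=C[Mg]Br
Why: Grignard 1,2-addition to the aldehyde brings in C2 and C3, and the new carbinol centre is racemic and is removed in the next step.

Step 10
Reactants: 12 5-Ar-pent-1-en-3-ol
Product: 13 5-Ar-pent-1-en-3-one
Conditions: Dess–Martin periodinane, NaHCO3, CH2Cl2, 0 °C
Reagents that add atoms: none
Why: Dess–Martin oxidation of the allylic alcohol under buffered, non-acidic conditions gives the vinyl ketone without touching the acetal.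

Step 11
Reactants: 13 5-Ar-pent-1-en-3-one
Product: 14 (3Z)-5-Ar-3-(tert-butyldimethylsilyloxy)penta-1,3-diene
Conditions: LiN(SiMe3)2, THF/DMPU, −78 °C; then t-BuMe2SiCl
Reagents that add atoms: tert-butyldimethylsilyl chloride, CC(C)(C)[Si](C)(C)Cl
Why: Kinetic deprotonation at the only enolisable position (C10) and O-silylation give the silyl dienol ether, and the Z enolate expected in the presence of DMPU places the arylmethyl group on the outside of the s-cis diene.

Step 12
Reactants: 4 (5R)-5-(MenO)-3-methylfuran-2(5H)-one; 14 (3Z)-5-Ar-3-(tert-butyldimethylsilyloxy)penta-1,3-diene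
Product: 15 (3R,3aR,4S,7aS)-4-(ArCH2)-5-(tert-butyldimethylsilyloxy)-3-(MenO)-7a-methyl-3a,4,7,7a-tetrahydroisobenzofuran-1(3H)-one (endo adduct)
Conditions: toluene, BHT (cat.), 130 °C, sealed tube
Reagents that add atoms: none
Why: A concerted, asynchronous normal-demand [4+2] cycloaddition (Diels–Alder reaction) in which the electron-rich 2-silyloxydiene 14 adds across the C4=C5 bond of the butenolide; the closest known reaction type is the thermal cycloaddition of 5-alkoxy-2(5H)-furanones with 2-silyloxybutadienes. Ring A (C1–C2–C3–C4–C5–C10) closes as a six-membered carbocycle by suprafacial formation of C3–C4 and C5–C10 on one face of the lactone. C4 and C5 are controlled by the C6 acetal centre, since the diene approaches anti to the menthyloxy group and the cis geometry of the ring alkene makes the lactone fusion cis, giving 4S,5R. C10 (10S) follows from the endo arrangement of the lactone beneath the diene together with the Z enol ether geometry, and it is of no lasting consequence because C10 later becomes sp2. The step needs regiocontrol and face control: the 2-silyloxy group makes C10 the nucleophilic terminus, which pairs with the electrophilic β-carbon C5 so that C3 meets the α-carbon C4, and the bulky acetal substituent shields one face. The α-methyl group slows the dienophile, hence concentrated heating in a sealed tube with a radical inhibitor.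

Step 13
Reactants: 15 Diels–Alder adduct
Product: 17 (3R,3aR,4S,5R,7aS)-4-(ArCH2)-5-hydroxy-3-(MenO)-7a-methylhexahydroisobenzofuran-1(3H)-one, via ketone 16 (not isolated)
Conditions: Bu4NF, AcOH, THF, −20 °C; then NaBH4, MeOH, −20 to 0 °C
Reagents that add atoms: none
Why: Fluoride cleaves the silyl enol ether with C-protonation at C2 while both acetals survive, and borohydride reduction of the ketone (hydride expected from the convex face) masks C1 as a carbinol of inconsequential configuration, because a C1 ketone would later intercept the aryl ketyl in a six-membered pinacol closure.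

Step 14
Reactants: 17 bicyclic C1 carbinol
Product: 18 (3aR,4S,5R,7aS)-4-(Ar'CH2)-3,5-dihydroxy-7a-methylhexahydroisobenzofuran-1(3H)-one (lactol, both C3 anomers)
Conditions: 2 M HCl, 1,4-dioxane, 60 °C
Reagents that add atoms: water, O
Why: Acid hydrolysis of both acetals releases the aryl aldehyde and the C6 aldehyde, the latter being held with the cis C19 acid as the ring lactol (pseudo-acid), which guards C5 against epimerisation and lets the menthol be recovered.

Step 15
Reactants: 18 lactol aldehyde
Product: 19 methyl (1S,2R,3S,4R)-2-formyl-3-(Ar'CH2)-4-hydroxy-1-methylcyclohexane-1-carboxylate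
Conditions: Me3SiCHN2, toluene/MeOH (4:1), 0 °C
Reagents that add atoms: (trimethylsilyl)diazomethane, C[Si](C)(C)C=[N+]=[N-]
Why: Esterification with a diazoalkane takes place on the open carboxylic acid tautomer of the pseudo-acid under neutral conditions, so the C6 aldehyde is set free without base and C5 is not epimerised.

Step 16
Reactants: 19 dialdehyde ester
Product: 21 (1R,4S,5R,10S)-1,7-dihydroxy-11,12,14-trimethoxy-9(10→20)abeo-abieta-8,11,13-trien-19,6-olide (C6/C7 not controlled), via diol ester 20 (not isolated)
Conditions: SmI2 (3 equiv), t-BuOH, THF, −78 to 0 °C; then aq. NaHCO3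
Reagents that add atoms: none
Why: Intramolecular pinacol coupling, in which electron transfer to the aryl aldehyde gives a ketyl that joins C7 to the C6 aldehyde in a seven-membered ring (ring B) through a samarium-bridged cis-diolate whose C6 alkoxide then lactonises onto the C19 ester, the new C6 and C7 centres being lost in the next step.

Step 17
Reactants: 21 7-hydroxy lactone
Product: 23 (1R,4S,5R,10S)-1-hydroxy-11,12,14-trimethoxy-9(10→20)abeo-abieta-6,8,11,13-tetraen-19,6-olide, via trifluoroacetate 22 (not isolated)
Conditions: (CF3CO)2O, i-Pr2NEt, CH2Cl2, −40 to 0 °C; then MeOH, NaHCO3, 0 °C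
Reagents that add atoms: none
Why: Dehydration by E1 elimination, in which the trifluoroacetate of the electron-rich benzylic C7 alcohol ionises and loses H6 (the only β-hydrogen) to give the enol lactone, while the unactivated C1 trifluoroacetate is inert, cannot trap the cation and is then cleaved by mild methanolysis.

Step 18
Reactants: 23 enol lactone carbinol
Product: 24 (4S,5R,10S)-11,12,14-trimethoxy-1-oxo-9(10→20)abeo-abieta-6,8,11,13-tetraen-19,6-olide
Conditions: Dess–Martin periodinane, NaHCO3, CH2Cl2, 0 °C to rt
Reagents that add atoms: none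
Why: Dess–Martin oxidation returns the C1 ketone under buffered conditions that leave the enol lactone untouched.

Step 19
Reactants: 24 tricyclic ketone
Product: 25 (4S,5R)-11,12,14-trimethoxy-1-oxo-9(10→20)abeo-abieta-6,8,10(20),11,13-pentaen-19,6-olide
Conditions: DDQ (1.3 equiv), 1,4-dioxane, 80 °C
Reagents that add atoms: none
Why: Quinone dehydrogenation, in which DDQ should abstract hydride from the benzylic C20 position activated by the ortho and para methoxy groups and loss of the acidic C10 proton next to the ketone then gives the arylidene ketone, whose ring-locked geometry is the only one possible.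

Step 20
Reactants: 25 dienone
Product: 26 (4S,5R)-12-methoxy-1,11,14-trioxo-9(10→20)abeo-abieta-6,8,10(20),12-tetraen-19,6-olide
Conditions: (NH4)2Ce(NO3)6 (2.5 equiv), MeCN/H2O, 0 °C
Reagents that add atoms: water, O
Why: Oxidative demethylation of the 1,2,4-trimethoxyarene by two one-electron oxidations with tetravalent cerium gives the para-quinone (C11, C14) and keeps the C12 methoxy group as a vinylogous ester.

Step 21
Reactants: 26 methoxyquinone
Product: 27 (4S,5R)-12-hydroxy-1,11,14-trioxo-9(10→20)abeo-abieta-6,8,10(20),12-tetraen-19,6-olide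
Conditions: BCl3 (1.5 equiv), CH2Cl2, −78 °C; then H2O
Reagents that add atoms: none
Why: Chelation-assisted ether cleavage, in which BCl3 bound between the C11 carbonyl and the C12 methoxy oxygen removes the methyl group as chloromethane at low temperature, a non-basic unmasking that spares the enol lactone.

Step 22
Reactants: 27 hydroxyquinone enone
Product: 29 target, via hydroquinone 28 (not isolated)
Conditions: NaBH4, CeCl3·7H2O, MeOH/THF, −78 °C; then air, pH 7 buffer, rt
Reagents that add atoms: none
Why: Luche reduction gives 1,2-reduction of the enone with hydride entering from the convex face that carries H5 and the C4 methyl group, away from the C5–C6 bond and the lactone, which sets 1R, and the hydroquinone formed alongside is re-oxidised to the hydroxyquinone by air.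

**Compound list**

1 | citraconic anhydride | CC1=CC(=O)OC1=O | starting material
2 | 5-hydroxy-3-methylfuran-2(5H)-one (racemic) | CC1=CC(O)OC1=O | intermediate
3 | (−)-menthol, (1R,2S,5R)-2-isopropyl-5-methylcyclohexan-1-ol | CC(C)[C@@H]1CC[C@@H](C)C[C@H]1O | starting material
4 | (5R)-5-[(1R,2S,5R)-menthyloxy]-3-methylfuran-2(5H)-one | CC1=C[C@H](O[C@@H]2C[C@H](C)CC[C@H]2C(C)C)OC1=O | intermediate
5 | 1,2,4-trimethoxybenzene | COc1ccc(OC)c(OC)c1 | starting material
6 | 2-(2,3,6-trimethoxyphenyl)propan-2-ol | COc1ccc(OC)c(C(C)(C)O)c1OC | intermediate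
7 | 2-isopropyl-1,3,4-trimethoxybenzene | COc1ccc(OC)c(C(C)C)c1OC | intermediate
8 | 3-isopropyl-2,4,5-trimethoxybenzaldehyde | COc1cc(C=O)c(OC)c(C(C)C)c1OC | intermediate
9 | 2-(3-isopropyl-2,4,5-trimethoxyphenyl)-5,5-dimethyl-1,3-dioxane | COc1cc(C2OCC(C)(C)CO2)c(OC)c(C(C)C)c1OC | intermediate
10 | 2-(2-iodo-5-isopropyl-3,4,6-trimethoxyphenyl)-5,5-dimethyl-1,3-dioxane | COc1c(I)c(C2OCC(C)(C)CO2)c(OC)c(C(C)C)c1OC | intermediate
11 | 3-[2-(5,5-dimethyl-1,3-dioxan-2-yl)-4-isopropyl-3,5,6-trimethoxyphenyl]propanal | COc1c(CCC=O)c(C2OCC(C)(C)CO2)c(OC)c(C(C)C)c1OC | intermediate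
12 | 5-Ar-pent-1-en-3-ol (racemic) | COc1c(CCC(O)C=C)c(C2OCC(C)(C)CO2)c(OC)c(C(C)C)c1OC | intermediate
13 | 5-Ar-pent-1-en-3-one | COc1c(CCC(=O)C=C)c(C2OCC(C)(C)CO2)c(OC)c(C(C)C)c1OC | intermediate
14 | (3Z)-5-Ar-3-(tert-butyldimethylsilyloxy)penta-1,3-diene | COc1c(C/C=C(\O[Si](C)(C)C(C)(C)C)C=C)c(C2OCC(C)(C)CO2)c(OC)c(C(C)C)c1OC | intermediate
15 | (3R,3aR,4S,7aS)-4-(ArCH2)-5-(tert-butyldimethylsilyloxy)-3-(MenO)-7a-methyl-3a,4,7,7a-tetrahydroisobenzofuran-1(3H)-one (endo adduct; 4S,5R,6R,10S in skeleton numbering) | COc1c(OC)c(C(C)C)c(OC)c(C3OCC(C)(C)CO3)c1C[C@@H]1C(O[Si](C)(C)C(C)(C)C)=CC[C@]4(C)C(=O)O[C@@H](O[C@@H]2C[C@H](C)CC[C@H]2C(C)C)[C@H]14 | intermediate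
16 | (3R,3aR,4S,7aS)-4-(ArCH2)-3-(MenO)-7a-methylhexahydroisobenzofuran-1,5-dione | COc1c(OC)c(C(C)C)c(OC)c(C3OCC(C)(C)CO3)c1C[C@@H]1C(=O)CC[C@]4(C)C(=O)O[C@@H](O[C@@H]2C[C@H](C)CC[C@H]2C(C)C)[C@H]14 | intermediate (not isolated)
17 | (3R,3aR,4S,5R,7aS)-4-(ArCH2)-5-hydroxy-3-(MenO)-7a-methylhexahydroisobenzofuran-1(3H)-one | COc1c(OC)c(C(C)C)c(OC)c(C3OCC(C)(C)CO3)c1C[C@@H]1[C@H](O)CC[C@]4(C)C(=O)O[C@@H](O[C@@H]2C[C@H](C)CC[C@H]2C(C)C)[C@H]14 | intermediate
18 | (3aR,4S,5R,7aS)-4-(Ar'CH2)-3,5-dihydroxy-7a-methylhexahydroisobenzofuran-1(3H)-one (both C3 anomers) | COc1c(OC)c(C(C)C)c(OC)c(C=O)c1C[C@@H]1[C@H](O)CC[C@]4(C)C(=O)OC(O)[C@H]14 | intermediate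
19 | methyl (1S,2R,3S,4R)-2-formyl-3-(Ar'CH2)-4-hydroxy-1-methylcyclohexane-1-carboxylate | COc1c(OC)c(C(C)C)c(OC)c(C=O)c1C[C@@H]1[C@H](O)CC[C@](C)(C(=O)OC)[C@@H]1C=O | intermediate
20 | methyl (1R,4S,5R,10S)-1,6,7-trihydroxy-11,12,14-trimethoxy-9(10→20)abeo-abieta-8,11,13-trien-19-oate (cis-6,7-diol, formed as its samarium diolate; C6/C7 not controlled) | COc1c(OC)c(C(C)C)c(OC)c2c1C[C@@H]1[C@H](O)CC[C@](C)(C(=O)OC)[C@@H]1C(O)C2O | intermediate (not isolated)
21 | (1R,4S,5R,10S)-1,7-dihydroxy-11,12,14-trimethoxy-9(10→20)abeo-abieta-8,11,13-trien-19,6-olide (C6/C7 not controlled) | COc1c(OC)c(C(C)C)c(OC)c2c1C[C@@H]1[C@H](O)CC[C@]3(C)C(=O)OC(C2O)[C@H]13 | intermediate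
22 | 1-O-trifluoroacetate of 23 | COc1c(OC)c(C(C)C)c(OC)c2c1C[C@@H]1[C@H](OC(=O)C(F)(F)F)CC[C@]3(C)C(=O)OC(=C2)[C@H]13 | intermediate (not isolated)
23 | (1R,4S,5R,10S)-1-hydroxy-11,12,14-trimethoxy-9(10→20)abeo-abieta-6,8,11,13-tetraen-19,6-olide | COc1c(OC)c(C(C)C)c(OC)c2c1C[C@@H]1[C@H](O)CC[C@]3(C)C(=O)OC(=C2)[C@H]13 | intermediate
24 | (4S,5R,10S)-11,12,14-trimethoxy-1-oxo-9(10→20)abeo-abieta-6,8,11,13-tetraen-19,6-olide | COc1c(OC)c(C(C)C)c(OC)c2c1C[C@@H]1C(=O)CC[C@]3(C)C(=O)OC(=C2)[C@H]13 | intermediate
25 | (4S,5R)-11,12,14-trimethoxy-1-oxo-9(10→20)abeo-abieta-6,8,10(20),11,13-pentaen-19,6-olide | COc1c(OC)c(C(C)C)c(OC)c2c1C=C1C(=O)CC[C@]3(C)C(=O)OC(=C2)[C@H]13 | intermediate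
26 | (4S,5R)-12-methoxy-1,11,14-trioxo-9(10→20)abeo-abieta-6,8,10(20),12-tetraen-19,6-olide | CC(C)C1=C(OC)C(=O)C2=C(C=C3OC(=O)[C@@]4(C)CCC(=O)C(=C2)[C@@H]34)C1=O | intermediate
27 | (4S,5R)-12-hydroxy-1,11,14-trioxo-9(10→20)abeo-abieta-6,8,10(20),12-tetraen-19,6-olide | CC(C)C1=C(O)C(=O)C2=C(C=C3OC(=O)[C@@]4(C)CCC(=O)C(=C2)[C@@H]34)C1=O | intermediate
28 | (1R,4S,5R)-1,11,12,14-tetrahydroxy-9(10→20)abeo-abieta-6,8,10(20),11,13-pentaen-19,6-olide | CC(C)c1c(O)c(O)c2c(c1O)C=C1OC(=O)[C@@]3(C)CC[C@@H](O)C(=C2)[C@@H]13 | intermediate (not isolated)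
29 | (1R,4S,5R)-1,12-dihydroxy-11,14-dioxo-9(10→20)abeo-abieta-6,8,10(20),12-tetraen-19,6-olide | CC(C)C1=C(O)C(=O)C2=C(C=C3OC(=O)[C@@]4(C)CC[C@@H](O)C(=C2)[C@@H]34)C1=O | target

**Step count**
Total: 22 steps. Longest linear sequence: 20 steps (steps 3–22, from 1,2,4-trimethoxybenzene 5 to 29).

**Steps most likely to fail, with fallbacks**

Step 12 (cycloaddition). The trisubstituted dienophile may add too slowly, so that the diene is lost by desilylation or polymerisation before it reacts, or the facial and endo preference erodes at the temperature needed. The fallback makes the same two bonds stepwise by an anionic double Michael sequence and sets out from enone 13 and butenolide 4. The lithium enolate of 13 (LiN(SiMe3)2, THF, −78 °C) should add through C10 to C5 of 4, anti to the menthyloxy group. The lactone enolate so formed should then close ring A by Michael addition of C4 to the vinyl ketone terminus C3. If the sequence stops after the first addition, the mono-adduct keto lactone F1 is isolated and cyclised with catalytic t-BuOK in THF. The route is rejoined at ketone 16, which is reduced with NaBH4 as in step 13.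

Step 16 (pinacol closure of ring B). The seven-membered ring may fail to close, the hindered aryl ketyl instead being reduced to the benzylic alcohol or coupling between molecules. The fallback sets out from dialdehyde 19. A McMurry coupling with low-valent titanium (TiCl3(DME)1.5, Zn–Cu couple, DME, reflux, high dilution) should give the benzocycloheptene ester F2. Cis-dihydroxylation of its C6=C7 bond (OsO4 cat., N-methylmorpholine N-oxide, acetone/H2O) leads to diol ester 20, which lactonises to 21, where the route is rejoined.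

Step 19 (dehydrogenation to C10=C20). DDQ may abstract hydride at C5, which is allylic to the enol lactone, instead of at C20, or it may oxidise the product further. The fallback sets out from ketone 24. Me3SiOTf/Et3N (CH2Cl2, 0 °C) should give the more substituted trimethylsilyl enol ether F3. N-bromosuccinimide at −78 °C should then give the C10 bromo ketone F4, with bromine entering on the convex face, cis to H5. DBU (toluene, rt) then removes HBr by an anti elimination that can only engage the benzylic C20 hydrogens, because H5 is syn to bromine. The route is rejoined at dienone 25.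

**Further compounds**
F1 | step 12 | (5R)-5-(MenO)-3-methyl-4-(1-Ar-3-oxopent-4-en-2-yl)dihydrofuran-2(3H)-one, side chain trans to the menthyloxy group, epimers at C3 and at the side-chain carbon | CC4C(=O)O[C@@H](O[C@@H]2C[C@H](C)CC[C@H]2C(C)C)[C@@H]4C(Cc1c(OC)c(OC)c(C(C)C)c(OC)c1C3OCC(C)(C)CO3)C(=O)C=C
F2 | step 16 | methyl (1R,4S,5R,10S)-1-hydroxy-11,12,14-trimethoxy-9(10→20)abeo-abieta-6,8,11,13-tetraen-19-oate | COc1c(OC)c(C(C)C)c(OC)c2c1C[C@@H]1[C@H](O)CC[C@](C)(C(=O)OC)[C@@H]1C=C2
F3 | step 19 | (4S,5R)-11,12,14-trimethoxy-1-(trimethylsilyloxy)-9(10→20)abeo-abieta-1(10),6,8,11,13-pentaen-19,6-olide | COc1c(OC)c(C(C)C)c(OC)c2c1CC1=C(O[Si](C)(C)C)CC[C@]3(C)C(=O)OC(=C2)[C@H]13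
F4 | step 19 | (4S,5R)-10-bromo-11,12,14-trimethoxy-1-oxo-9(10→20)abeo-abieta-6,8,11,13-tetraen-19,6-olide, bromine cis to H5 | COc1c(OC)c(C(C)C)c(OC)c2c1C[C@]1(Br)C(=O)CC[C@]3(C)C(=O)OC(=C2)[C@H]13
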